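**Plan**

Atom labels (used only in this text) follow the order of the target SMILES: C1 = methyl on C2; ring A = C3, C4, C5, C6 (methyl C7), C8; ring B = C2, C3, C8, C9, C10, C11 (methyl C12), C13, C25; ring C = C13, C14, C15 (carboxyl C16), C23, C24, C25 (OH); ring D = C15, C17, C18, C19 (isopropyl C20–C22), C23. β is the face of the hydrindane that carries C16, α the other face.
Retrosynthesis: first C19–C20, back to a ring-D ketone; then C8–C9 with C2–O re-formed (retro-Claisen), turning ring B into a δ-lactone on ring C that carries ring A as a cyclopentenyl group; then C2–C1, C2–C3, C25–C2 and C13–C11, back to a hydrindanone; last C15–C23 and C13–C14 together (retro-[4+2]), back to an open-chain triene.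
Forward: the chain C23–C19–C18–C17–C15(=C14) is assembled from a four-carbon chiral-pool acetonide; rings D and C close together in the cycloaddition; the C11 and C2 arms are added to ring C; ring A arrives as a cyclopentenyl triflate; ring B closes last by lactone methylenation and [3,3] ring expansion, followed by deoxygenation at C10, isopropylation at C19 and ester cleavage.
Enabling feature: cyclohexane ring C shares the carboxyl-bearing quaternary C15 and the ring-fusion CH C23 with cyclopentane ring D and carries its oxygen at C25, para to C15. Ring C is therefore a cyclohexene retron made from a 2-siloxydiene (C13=C25–C24=C23) and a 2-substituted acrylate (C15=C14) joined by C17–C18–C19.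
Stereochemistry: the bought C19–O centre directs C15 and C23 in the cycloaddition and is later erased. C13 and C25 follow from the chair of ring C, C11 from (R)-lactate with inversion, C2 from Felkin–Anh addition, C6 from a catalytic asymmetric conjugate reduction, C8 from chirality transfer in the chair-like Claisen transition state, and C19 from hydrogenation on the face opposite the angular ester.

Key step: step 10

Remark on the chemistry: an allylic substituent on the diene side of the tether is expected to end up trans to the angular ester in this cycloaddition, whereas isopropyl and carboxyl are cis in the target; the allylic centre is therefore carried as a silyl ether, which does the relaying, and C19 is set at the end by hydrogenation.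

**Route**

Step 1
Reactants: 1 (R)-2-(2,2-dimethyl-1,3-dioxolan-4-yl)ethan-1-ol
Product: 2 (4R)-4-(2-iodoethyl)-2,2-dimethyl-1,3-dioxolane
Conditions: I2, PPh3, imidazole, CH2Cl2, 0 → 23 °C
Reagents that add atoms: iodine, [I][I]
Why: Appel iodination (SN2 displacement of the alkoxyphosphonium ion by iodide) converts the primary alcohol into the electrophile for step 2, and the imidazole buffer protects the acetonide and the untouched C19 stereocentre.

Step 2
Reactants: 2 (4R)-4-(2-iodoethyl)-2,2-dimethyl-1,3-dioxolane; 3 trimethyl phosphonoacetate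
Product: 5 methyl 2-(dimethoxyphosphoryl)-4-[(4R)-2,2-dimethyl-1,3-dioxolan-4-yl]butanoate (both epimers at the phosphonate carbon), via sodium phosphonoacetate enolate 4 (not isolated)
Conditions: NaH, DMF, 0 °C; then 2, 60 °C
Reagents that add atoms: none
Why: SN2 alkylation of the stabilised phosphonate carbanion by the primary iodide makes the C17–C15 bond, and the new centre at C15 is irrelevant because it becomes sp2 in step 3.

Step 3
Reactants: 5 methyl 2-(dimethoxyphosphoryl)-4-[(4R)-2,2-dimethyl-1,3-dioxolan-4-yl]butanoate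
Product: 6 methyl 4-[(4R)-2,2-dimethyl-1,3-dioxolan-4-yl]-2-methylidenebutanoate
Conditions: aq. CH2O (37%), K2CO3, THF/H2O, 23 → 50 °C
Reagents that add atoms: formaldehyde, C=O
Why: Horner–Wadsworth–Emmons olefination with formaldehyde, the standard entry to 2-substituted acrylates, creates the dienophile C15=C14 under mild carbonate conditions.

Step 4
Reactants: 6 methyl 4-[(4R)-2,2-dimethyl-1,3-dioxolan-4-yl]-2-methylidenebutanoate
Product: 7 methyl (5R)-5,6-dihydroxy-2-methylidenehexanoate
Conditions: PPTS (0.1 equiv), MeOH, 23 °C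
Reagents that add atoms: none
Why: Acid-catalysed transketalisation in methanol removes the acetonide, the mild catalyst keeping the secondary alcohol from lactonising onto the ester.

Step 5
Reactants: 7 methyl (5R)-5,6-dihydroxy-2-methylidenehexanoate
Product: 8 methyl (5R)-5,6-bis[(tert-butyldimethylsilyl)oxy]-2-methylidenehexanoate
Conditions: TBSCl, imidazole, DMF, 23 °C
Reagents that add atoms: tert-butyldimethylsilyl chloride, CC(C)(C)[Si](C)(C)Cl
Why: Standard silylation of both hydroxyl groups, the C19 ether being the group that will later steer the cycloaddition.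

Step 6
Reactants: 8 methyl (5R)-5,6-bis[(tert-butyldimethylsilyl)oxy]-2-methylidenehexanoate
Product: 9 methyl (5R)-5-[(tert-butyldimethylsilyl)oxy]-6-hydroxy-2-methylidenehexanoate
Conditions: HF·pyridine, pyridine, THF, 0 °C
Reagents that add atoms: none
Why: Selective desilylation, the primary silyl ether being cleaved much faster by buffered fluoride than the hindered secondary one.

Step 7
Reactants: 9 methyl (5R)-5-[(tert-butyldimethylsilyl)oxy]-6-hydroxy-2-methylidenehexanoate
Product: 10 methyl (5R)-5-[(tert-butyldimethylsilyl)oxy]-2-methylidene-6-oxohexanoate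
Conditions: Dess–Martin periodinane, CH2Cl2, 0 → 23 °C
Reagents that add atoms: none
Why: Dess–Martin oxidation gives the α-silyloxy aldehyde under neutral conditions that do not epimerise C19.

Step 8
Reactants: 10 methyl (5R)-5-[(tert-butyldimethylsilyl)oxy]-2-methylidene-6-oxohexanoate; 11 1-(triphenyl-λ5-phosphanylidene)propan-2-one
Product: 12 methyl (5R,6E)-5-[(tert-butyldimethylsilyl)oxy]-2-methylidene-8-oxonon-6-enoate
Conditions: toluene, 70 °C
Reagents that add atoms: none
Why: Wittig reaction with the stabilised acetonyl ylide gives the (E)-enone (C23=C24) without added base, so the α-oxygenated stereocentre is preserved.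

Step 9
Reactants: 12 methyl (5R,6E)-5-[(tert-butyldimethylsilyl)oxy]-2-methylidene-8-oxonon-6-enoate
Product: 13 methyl (5R,6E)-5,8-bis[(tert-butyldimethylsilyl)oxy]-2-methylidenenona-6,8-dienoate
Conditions: TBSOTf, Et3N, CH2Cl2, −78 → 0 °C
Reagents that add atoms: tert-butyldimethylsilyl trifluoromethanesulfonate, CC(C)(C)[Si](C)(C)OS(=O)(=O)C(F)(F)F
Why: Soft enolisation (silyl triflate and amine) deprotonates the methyl ketone at its kinetic α′ methyl group and traps the cross-conjugated enol as the 2-siloxydiene, the ester having no α-hydrogen.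

Step 10
Reactants: 13 methyl (5R,6E)-5,8-bis[(tert-butyldimethylsilyl)oxy]-2-methylidenenona-6,8-dienoate
Product: 14 methyl (3R,3aR,7aS)-3,5-bis[(tert-butyldimethylsilyl)oxy]-2,3,3a,6,7,7a-hexahydro-1H-indene-7a-carboxylate (trans ring fusion; C16 ester β, C23–H α, C19–OTBS α)
Conditions: toluene (0.005 M), BHT (5 mol %), 120 °C, sealed tube
Reagents that add atoms: none
Why: Thermal, concerted but asynchronous [4+2] cycloaddition in which the nucleophilic diene terminus C13 bonds to the acrylate CH2 (C14) and the substituted diene terminus C23 to the acrylate α-carbon C15; the closest known reaction type is the intramolecular Diels–Alder reaction of (E)-1,3,8-nonatrienes that carry the activating group on the internal dienophile carbon. Ring D is closed as a five-membered ring by the C23–C15 bond across the three-carbon tether, and ring C is closed as the cyclohexene by the C23–C15 and C13–C14 bonds in the same event, the regiochemistry being fixed by the tether and matched to the polarity of the siloxydiene and the acrylate. C15 is controlled by the C19 stereocentre: the bulky silyloxy group avoids the position next to the ester (1,3-repulsion across the forming ring, A(1,3) strain with the diene hydrogen) and turns away from the dienophile, so the ester is delivered to the face trans to the C19 oxygen. C23 is controlled by the endo orientation of the ester with the tether exo, which gives the trans ring fusion. The step therefore needs facial and endo selectivity, which the (E)-diene, the single allylic stereocentre and the short tether should provide; a Lewis acid is avoided because the allylic silyl ether next to the siloxydiene could ionise. The product is a regiodefined silyl enol ether of the C25 ketone.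

Step 11
Reactants: 14 methyl (3R,3aR,7aS)-3,5-bis[(tert-butyldimethylsilyl)oxy]-2,3,3a,6,7,7a-hexahydro-1H-indene-7a-carboxylate
Product: 15 methyl (3R,3aR,7aS)-3-[(tert-butyldimethylsilyl)oxy]-5-oxooctahydro-1H-indene-7a-carboxylate
Conditions: 1 M aq. HCl, THF, 0 °C
Reagents that add atoms: none
Why: Brief aqueous acid hydrolyses the silyl enol ether to the C25 ketone much faster than it cleaves the secondary alkyl silyl ether, and no stereocentre is affected because C24 becomes CH2.

Step 12
Reactants: 15 methyl (3R,3aR,7aS)-3-[(tert-butyldimethylsilyl)oxy]-5-oxooctahydro-1H-indene-7a-carboxylate; 16 ethyl (2R)-2-{[(trifluoromethyl)sulfonyl]oxy}propanoate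
Product: 18 γ-keto ester (15 carrying at C13, α and equatorial, the side chain (R)-CH(CH3)CO2Et; C11 R), via lithium C13 enolate 17 (not isolated)
Conditions: LiN(i-Pr)2, THF, −78 °C; then 16, −78 → −30 °C
Reagents that add atoms: none
Why: Kinetic enolate formation takes place at C13, away from the ring fusion, and SN2 alkylation by the lactate-derived triflate (inversion at C11) occurs on the face opposite the axial angular ester, which places the new side chain equatorial at C13.

Step 13
Reactants: 18 γ-keto ester
Product: 19 tertiary alcohol (C25: OH α and axial, vinyl β and equatorial)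
Conditions: vinylmagnesium bromide, THF, −78 °C; aq. NH4Cl quench at −78 °C
Reagents that add atoms: vinylmagnesium bromide, C=C[Mg]Br
Why: Grignard 1,2-addition to the ketone is faster than attack on either ester at −78 °C, and equatorial approach of the vinyl group, trans to the C13 side chain, gives the axial C25 hydroxyl and the equatorial C25–C2 bond of the target.

Step 14
Reactants: 19 tertiary alcohol
Product: 20 C25 triethylsilyl ether of 19
Conditions: TESOTf, 2,6-lutidine, CH2Cl2, −78 → 0 °C
Reagents that add atoms: triethylsilyl trifluoromethanesulfonate, CC[Si](CC)(CC)OS(=O)(=O)C(F)(F)F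
Why: Silylation of the tertiary alcohol with the reactive silyl triflate masks the C25 oxygen, so that it can neither form a γ-lactone with the C10 ester nor interfere with the later organometallic and methylenation steps.

Step 15
Reactants: 20 C25 triethylsilyl ether of 19
Product: 22 α-silyloxy aldehyde (C2 = CHO on C25), via secondary ozonide 21 (not isolated)
Conditions: O3, CH2Cl2, −78 °C; then PPh3, −78 → 23 °C
Reagents that add atoms: ozone, [O-][O+]=O
Why: Ozonolysis with reductive work-up cleaves the only C=C bond of the molecule to the non-enolisable aldehyde at C2.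

Step 16
Reactants: 23 3-methylcyclopent-2-en-1-one
Product: 26 (3R)-3-methylcyclopent-1-en-1-yl trifluoromethanesulfonate, via bis(cyclopentenyloxy)diphenylsilane 24 (not isolated), via lithium cyclopentenolate 25 (not isolated)
Conditions: CuCl (5 mol %), NaOt-Bu (5 mol %), (R)-p-tol-BINAP (5 mol %), Ph2SiH2 (0.55 equiv), toluene, 0 °C; then MeLi, THF, 0 °C; then PhNTf2, −78 → 0 °C
Reagents that add atoms: N-phenylbis(trifluoromethanesulfonimide), O=S(=O)(N(c1ccccc1)S(=O)(=O)C(F)(F)F)C(F)(F)F
Why: Copper hydride-catalysed asymmetric conjugate reduction sets C6 through the chiral bisphosphine (the ligand antipode is taken if it proves to give the (S) series) and delivers the regiodefined C3=C8 enol silyl ether, which is converted through the lithium enolate into the enol triflate without loss of regiochemistry.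

Step 17
Reactants: 22 α-silyloxy aldehyde; 26 (3R)-3-methylcyclopent-1-en-1-yl trifluoromethanesulfonate
Product: 27 allylic alcohols (both epimers at C2; ring A attached through C3)
Conditions: CrCl2 (4 equiv), NiCl2 (2 mol %), DMF, 23 °C
Reagents that add atoms: none
Why: Nozaki–Hiyama–Kishi coupling adds the alkenylchromium reagent chemoselectively to the hindered aldehyde (C2–C3 bond) in the presence of both esters, and the configuration of the new carbinol is immaterial because it is oxidised next.

Step 18
Reactants: 27 allylic alcohols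
Product: 28 enone (C2 ketone between C25 and the cyclopentenyl ring)
Conditions: Dess–Martin periodinane, CH2Cl2, 0 → 23 °C
Reagents that add atoms: none
Why: Dess–Martin oxidation of the allylic alcohol gives the enone whose carbonyl carbon is C2.

Step 19
Reactants: 28 enone
Product: 30 δ-lactone (ring O–C10(=O)–C11–C13–C25–C2, trans-fused to ring C; C11 methyl equatorial; C2 R with axial methyl and equatorial cyclopentenyl), via lithium C2 alkoxide 29 (not isolated)
Conditions: MeLi, THF, −78 °C; then 23 °C; aq. NH4Cl
Reagents that add atoms: methyllithium, [Li]C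
Why: 1,2-Addition of MeLi to the enone under Felkin–Anh control (methyl anti to the C25–OSiEt3 bond, the cyclopentenyl group turned towards the C24 methylene and away from the C13 side chain) sets C2, and on warming the tertiary alkoxide closes the δ-lactone onto the ethyl ester (intramolecular transesterification), the C25 oxygen being blocked as its silyl ether.

Step 20
Reactants: 30 δ-lactone
Product: 31 2-methylidenetetrahydropyran (exocyclic enol ether C10=C9)
Conditions: Cp2TiMe2 (2 equiv), toluene, 70 °C, dark
Reagents that add atoms: dimethyltitanocene, C[Ti](C)(C1C=CC=C1)C1C=CC=C1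
Why: Petasis methylenation by the titanium methylidene converts the lactone carbonyl into the exocyclic enol ether faster than the hindered angular methyl ester and without base, so C11 is not epimerised.

Step 21
Reactants: 31 2-methylidenetetrahydropyran
Product: 32 cyclooct-4-enone (rings A–B–C–D complete; C10 ketone; C2=C3 tetrasubstituted, C1 cis to C4; C8 S)
Conditions: toluene, i-Pr2NEt (0.2 equiv), sealed tube, 185 °C
Reagents that add atoms: none
Why: Thermal Claisen rearrangement ([3,3]) of the 2-methylidene-6-alkenyltetrahydropyran through a chair-like transition state, reached from a boat form of the tetrahydropyran in which the equatorial cyclopentenyl group swings over the enol ether: the C8–C9 bond forms while C2–O breaks, ring B results as the cyclooctenone with the cis-in-ring C2=C3 alkene, and chirality transfer from C2 creates C8 on the face anti to the C6 methyl.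

Step 22
Reactants: 32 cyclooct-4-enone
Product: 33 C10 tosylhydrazone
Conditions: TsNHNH2, EtOH, 50 °C
Reagents that add atoms: 4-methylbenzenesulfonohydrazide, Cc1ccc(cc1)S(=O)(=O)NN
Why: Condensation of the C10 ketone with the sulfonyl hydrazide gives the tosylhydrazone under nearly neutral conditions that the tertiary allylic silyl ether tolerates.

Step 23
Reactants: 33 C10 tosylhydrazone
Product: 35 bis-silyl ether of the methyl ester with C10 as CH2, via N-boryl tosylhydrazine 34 (not isolated)
Conditions: catecholborane, CHCl3, 0 °C; then NaOAc·3H2O, 60 °C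
Reagents that add atoms: none
Why: Hydride reduction of the tosylhydrazone by catecholborane followed by acetate-induced loss of sulfinate and N2 from the diazene replaces C=N by CH2 (reductive deoxygenation of a ketone) without a free radical at C10 that could add across the ring to the C2=C3 alkene.

Step 24
Reactants: 35 bis-silyl ether
Product: 36 diol (C25–OH tertiary, C19–OH secondary and α)
Conditions: Bu4NF, THF, 50 °C
Reagents that add atoms: none
Why: Fluoride cleaves both silyl ethers, freeing the tertiary C25 alcohol of the target and the secondary C19 alcohol needed for the isopropyl installation.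

Step 25
Reactants: 36 diol
Product: 37 ring-D ketone (C19=O)
Conditions: Dess–Martin periodinane, CH2Cl2, 0 °C
Reagents that add atoms: none
Why: Dess–Martin oxidation converts the secondary C19 alcohol into the ketone while the tertiary allylic alcohol cannot be oxidised.

Step 26
Reactants: 37 ring-D ketone
Product: 39 enol triflate (C18=C19, triflate on C19), via dipotassium alkoxide enolate 38 (not isolated)
Conditions: KN(SiMe3)2 (2.2 equiv), THF, −78 °C; then PhNTf2, −78 → 0 °C; aq. NH4Cl
Reagents that add atoms: N-phenylbis(trifluoromethanesulfonimide), O=S(=O)(N(c1ccccc1)S(=O)(=O)C(F)(F)F)C(F)(F)F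
Why: Kinetic deprotonation with the hindered amide base (the first equivalent is consumed by the tertiary alcohol) occurs at the C18 methylene and not at the ring-fusion C23–H, and O-sulfonylation of the enolate gives the enol triflate.

Step 27
Reactants: 39 enol triflate
Product: 40 cyclopentene (C18=C19 with isopropyl on C19)
Conditions: i-PrMgCl (3 equiv), Fe(acac)3 (5 mol %), THF/NMP, −30 °C; aq. NH4Cl
Reagents that add atoms: isopropylmagnesium chloride, CC(C)[Mg]Cl
Why: Iron-catalysed Kumada-type cross-coupling of the alkenyl triflate with the secondary Grignard reagent forms the C19–C20 bond at low temperature, where the hindered methyl ester is not attacked.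

Step 28
Reactants: 40 cyclopentene
Product: 41 methyl ester of sesterfisheric acid
Conditions: H2 (1 atm), PtO2, EtOAc, 23 °C
Reagents that add atoms: none
Why: Heterogeneous hydrogenation of the trisubstituted ring-D alkene from the α face, opposite the angular ester and the C24 methylene, sets C19 with the isopropyl group cis to the ester, while the tetrasubstituted C2=C3 alkene is too hindered to react.

Step 29
Reactants: 41 methyl ester of sesterfisheric acid
Product: 42 sesterfisheric acid
Conditions: n-PrSLi, HMPA, 23 °C; then dilute aq. HCl to pH 4, 0 °C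
Reagents that add atoms: none
Why: SN2 demethylation of the hindered angular methyl ester by thiolate (attack at the methyl carbon) liberates the carboxylic acid without exposing the tertiary allylic alcohol to strong acid or to forcing hydroxide.

**Compound list**

1 | (R)-2-(2,2-dimethyl-1,3-dioxolan-4-yl)ethan-1-ol | CC1(C)OC[C@@H](CCO)O1 | starting material
2 | (4R)-4-(2-iodoethyl)-2,2-dimethyl-1,3-dioxolane | CC1(C)OC[C@@H](CCI)O1 | intermediate
3 | trimethyl phosphonoacetate | COC(=O)CP(=O)(OC)OC | starting material
4 | sodium enolate of trimethyl phosphonoacetate | [Na+].COC(=O)[CH-]P(=O)(OC)OC | intermediate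
5 | methyl 2-(dimethoxyphosphoryl)-4-[(4R)-2,2-dimethyl-1,3-dioxolan-4-yl]butanoate (both epimers at the phosphonate carbon) | CC1(C)OC[C@@H](CCC(C(=O)OC)P(=O)(OC)OC)O1 | intermediate
6 | methyl 4-[(4R)-2,2-dimethyl-1,3-dioxolan-4-yl]-2-methylidenebutanoate | CC1(C)OC[C@@H](CCC(=C)C(=O)OC)O1 | intermediate
7 | methyl (5R)-5,6-dihydroxy-2-methylidenehexanoate | OC[C@H](O)CCC(=C)C(=O)OC | intermediate
8 | methyl (5R)-5,6-bis[(tert-butyldimethylsilyl)oxy]-2-methylidenehexanoate | CC(C)(C)[Si](C)(C)OC[C@H](O[Si](C)(C)C(C)(C)C)CCC(=C)C(=O)OC | intermediate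
9 | methyl (5R)-5-[(tert-butyldimethylsilyl)oxy]-6-hydroxy-2-methylidenehexanoate | OC[C@H](O[Si](C)(C)C(C)(C)C)CCC(=C)C(=O)OC | intermediate
10 | methyl (5R)-5-[(tert-butyldimethylsilyl)oxy]-2-methylidene-6-oxohexanoate | O=C[C@H](O[Si](C)(C)C(C)(C)C)CCC(=C)C(=O)OC | intermediate
11 | 1-(triphenyl-λ5-phosphanylidene)propan-2-one | CC(=O)C=P(c1ccccc1)(c1ccccc1)c1ccccc1 | starting material
12 | methyl (5R,6E)-5-[(tert-butyldimethylsilyl)oxy]-2-methylidene-8-oxonon-6-enoate | CC(=O)/C=C/[C@H](O[Si](C)(C)C(C)(C)C)CCC(=C)C(=O)OC | intermediate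
13 | methyl (5R,6E)-5,8-bis[(tert-butyldimethylsilyl)oxy]-2-methylidenenona-6,8-dienoate | C=C(O[Si](C)(C)C(C)(C)C)/C=C/[C@H](O[Si](C)(C)C(C)(C)C)CCC(=C)C(=O)OC | intermediate
14 | methyl (3R,3aR,7aS)-3,5-bis[(tert-butyldimethylsilyl)oxy]-2,3,3a,6,7,7a-hexahydro-1H-indene-7a-carboxylate | C1C[C@@]2(C(=O)OC)CC[C@@H](O[Si](C)(C)C(C)(C)C)[C@@H]2C=C1O[Si](C)(C)C(C)(C)C | intermediate
15 | methyl (3R,3aR,7aS)-3-[(tert-butyldimethylsilyl)oxy]-5-oxooctahydro-1H-indene-7a-carboxylate | O=C1CC[C@@]2(C(=O)OC)CC[C@@H](O[Si](C)(C)C(C)(C)C)[C@@H]2C1 | intermediate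
16 | ethyl (2R)-2-{[(trifluoromethyl)sulfonyl]oxy}propanoate | CCOC(=O)[C@@H](C)OS(=O)(=O)C(F)(F)F | starting material
17 | lithium enolate of 15 (C13=C25) | [Li+].[O-]C1=CC[C@@]2(C(=O)OC)CC[C@@H](O[Si](C)(C)C(C)(C)C)[C@@H]2C1 | intermediate
18 | γ-keto ester: 15 with (R)-CH(CH3)CO2Et at C13 (α, equatorial) | CCOC(=O)[C@H](C)[C@H]1C[C@@]2(C(=O)OC)CC[C@@H](O[Si](C)(C)C(C)(C)C)[C@@H]2CC1=O | intermediate
19 | tertiary alcohol: 18 with axial α-OH and equatorial β-vinyl at C25 | CCOC(=O)[C@H](C)[C@H]1C[C@@]2(C(=O)OC)CC[C@@H](O[Si](C)(C)C(C)(C)C)[C@@H]2C[C@]1(O)C=C | intermediate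
20 | C25 triethylsilyl ether of 19 | CCOC(=O)[C@H](C)[C@H]1C[C@@]2(C(=O)OC)CC[C@@H](O[Si](C)(C)C(C)(C)C)[C@@H]2C[C@]1(O[Si](CC)(CC)CC)C=C | intermediate
21 | secondary ozonide of 20 (1,2,4-trioxolane on C25) | CCOC(=O)[C@H](C)[C@H]1C[C@@]2(C(=O)OC)CC[C@@H](O[Si](C)(C)C(C)(C)C)[C@@H]2C[C@]1(O[Si](CC)(CC)CC)C3OCOO3 | intermediate
22 | α-silyloxy aldehyde (C2 = CHO on C25) | CCOC(=O)[C@H](C)[C@H]1C[C@@]2(C(=O)OC)CC[C@@H](O[Si](C)(C)C(C)(C)C)[C@@H]2C[C@]1(O[Si](CC)(CC)CC)C=O | intermediate
23 | 3-methylcyclopent-2-en-1-one | CC1=CC(=O)CC1 | starting material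
24 | bis{[(3R)-3-methylcyclopent-1-en-1-yl]oxy}diphenylsilane | c1ccccc1[Si](OC2=C[C@H](C)CC2)(OC2=C[C@H](C)CC2)c1ccccc1 | intermediate
25 | lithium (3R)-3-methylcyclopent-1-en-1-olate | [Li+].[O-]C1=C[C@H](C)CC1 | intermediate
26 | (3R)-3-methylcyclopent-1-en-1-yl trifluoromethanesulfonate | O=S(=O)(OC1=C[C@H](C)CC1)C(F)(F)F | intermediate
27 | allylic alcohols: 22 with the cyclopentenyl ring added at C2 (both C2 epimers) | CCOC(=O)[C@H](C)[C@H]1C[C@@]2(C(=O)OC)CC[C@@H](O[Si](C)(C)C(C)(C)C)[C@@H]2C[C@]1(O[Si](CC)(CC)CC)C(O)C3=C[C@H](C)CC3 | intermediate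
28 | enone: C2 ketone between C25 and the (3R)-3-methylcyclopentenyl ring | CCOC(=O)[C@H](C)[C@H]1C[C@@]2(C(=O)OC)CC[C@@H](O[Si](C)(C)C(C)(C)C)[C@@H]2C[C@]1(O[Si](CC)(CC)CC)C(=O)C3=C[C@H](C)CC3 | intermediate
29 | lithium alkoxide of the C2 tertiary alcohol (C2 R) | [Li+].CCOC(=O)[C@H](C)[C@H]1C[C@@]2(C(=O)OC)CC[C@@H](O[Si](C)(C)C(C)(C)C)[C@@H]2C[C@]1(O[Si](CC)(CC)CC)[C@](C)([O-])C3=C[C@H](C)CC3 | intermediate
30 | δ-lactone, trans-fused to ring C; C11 methyl equatorial; C2 R (methyl axial, cyclopentenyl equatorial) | O=C1[C@H](C)[C@H]2C[C@@]3(C(=O)OC)CC[C@@H](O[Si](C)(C)C(C)(C)C)[C@@H]3C[C@]2(O[Si](CC)(CC)CC)[C@@](C)(C4=C[C@H](C)CC4)O1 | intermediate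
31 | 2-methylidenetetrahydropyran from 30 (C10=C9) | C=C1[C@H](C)[C@H]2C[C@@]3(C(=O)OC)CC[C@@H](O[Si](C)(C)C(C)(C)C)[C@@H]3C[C@]2(O[Si](CC)(CC)CC)[C@@](C)(C4=C[C@H](C)CC4)O1 | intermediate
32 | tetracyclic cyclooct-4-enone (C10 ketone; C6 R, C8 S) | C/C1=C2\CC[C@@H](C)[C@@H]2CC(=O)[C@H](C)[C@H]2C[C@@]3(C(=O)OC)CC[C@@H](O[Si](C)(C)C(C)(C)C)[C@@H]3C[C@]12O[Si](CC)(CC)CC | intermediate
33 | C10 tosylhydrazone of 32 | C/C1=C2\CC[C@@H](C)[C@@H]2CC(=NNS(=O)(=O)c4ccc(C)cc4)[C@H](C)[C@H]2C[C@@]3(C(=O)OC)CC[C@@H](O[Si](C)(C)C(C)(C)C)[C@@H]3C[C@]12O[Si](CC)(CC)CC | intermediate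
34 | N-(1,3,2-benzodioxaborol-2-yl) tosylhydrazine at C10 | C/C1=C2\CC[C@@H](C)[C@@H]2CC(N(NS(=O)(=O)c4ccc(C)cc4)B4Oc5ccccc5O4)[C@H](C)[C@H]2C[C@@]3(C(=O)OC)CC[C@@H](O[Si](C)(C)C(C)(C)C)[C@@H]3C[C@]12O[Si](CC)(CC)CC | intermediate
35 | bis-silyl ether, C10 = CH2 | C/C1=C2\CC[C@@H](C)[C@@H]2CC[C@H](C)[C@H]2C[C@@]3(C(=O)OC)CC[C@@H](O[Si](C)(C)C(C)(C)C)[C@@H]3C[C@]12O[Si](CC)(CC)CC | intermediate
36 | diol (C25–OH, C19–OH α) | C/C1=C2\CC[C@@H](C)[C@@H]2CC[C@H](C)[C@H]2C[C@@]3(C(=O)OC)CC[C@@H](O)[C@@H]3C[C@]12O | intermediate
37 | ring-D ketone (C19=O) | C/C1=C2\CC[C@@H](C)[C@@H]2CC[C@H](C)[C@H]2C[C@@]3(C(=O)OC)CCC(=O)[C@@H]3C[C@]12O | intermediate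
38 | dipotassium C25 alkoxide C18=C19 enolate of 37 | [K+].[K+].C/C1=C2\CC[C@@H](C)[C@@H]2CC[C@H](C)[C@H]2C[C@@]3(C(=O)OC)CC=C([O-])[C@@H]3C[C@]12[O-] | intermediate
39 | enol triflate (C18=C19) | C/C1=C2\CC[C@@H](C)[C@@H]2CC[C@H](C)[C@H]2C[C@@]3(C(=O)OC)CC=C(OS(=O)(=O)C(F)(F)F)[C@@H]3C[C@]12O | intermediate
40 | isopropylcyclopentene (C18=C19) | C/C1=C2\CC[C@@H](C)[C@@H]2CC[C@H](C)[C@H]2C[C@@]3(C(=O)OC)CC=C(C(C)C)[C@@H]3C[C@]12O | intermediate
41 | methyl ester of sesterfisheric acid | C/C1=C2\CC[C@@H](C)[C@@H]2CC[C@H](C)[C@H]2C[C@@]3(C(=O)OC)CC[C@H](C(C)C)[C@@H]3C[C@]12O | intermediate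
42 | sesterfisheric acid | C/C1=C2\CC[C@@H](C)[C@@H]2CC[C@H](C)[C@H]2C[C@@]3(C(=O)O)CC[C@H](C(C)C)[C@@H]3C[C@]12O | target

**Count**

Total: 29 steps. Longest linear sequence: 28 steps (steps 1–15 and 17–29, from 1 to 42); step 16 is the only side branch.

**Steps most likely to fail**

1. Step 10. Ring-fusion selectivity may erode if the tether rather than the ester takes the endo position (cis-fused adduct), and facial selectivity may be lower than hoped. Fallback, from 12 back to 15: the annulation is run as an anionic double Michael addition. LiN(SiMe3)2 (THF, −78 °C) deprotonates the methyl ketone 12 to the cross-conjugated lithium dienolate F1, in which lithium bridges the enolate oxygen and the ester carbonyl and so holds the ester over the dienolate. Michael addition of C13 to C14 and closure of the resulting ester enolate onto C23 (−78 → 0 °C) give the lithium C24 enolate F2, and protonation gives ketone 15, so 13 and 14 are bypassed. If only the facial sense is opposite to the one expected, the enantiomer of 1 is bought and nothing else changes, because C19 is erased later.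

2. Step 21. The boat-shaped tetrahydropyran that the rearrangement needs may raise the barrier enough for heterolysis of the tertiary allylic C2–O bond and elimination to win. Fallback, from 31 back to 35: i-Bu3Al (CH2Cl2, −78 → 23 °C) promotes the [3,3] shift by coordination to the ether oxygen and reduces the C10 ketone as it forms, giving the cyclooct-4-enol F3 (either C10 epimer). NaH, CS2 and MeI (THF) convert it into the xanthate F4. Barton–McCombie reduction (Bu3SnH 0.5 M, AIBN, toluene, 90 °C; the high stannane concentration outruns transannular addition of the C10 radical) gives 35, so 32–34 are bypassed.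

3. Step 19. The addition at C2 may take the wrong facial course; the epimer with an axial cyclopentenyl group cannot deliver C8 correctly. Fallback, from 22 and 26 back to 30: the two carbon groups are added in the reverse order, so that the same facial preference gives the required epimer. MeMgBr (THF, −78 °C) adds to aldehyde 22 to give the secondary alcohols F5, and Dess–Martin periodinane oxidises them to the methyl ketone F6. Triflate 26 is converted with Me3SnSnMe3, Pd(PPh3)4 and LiCl (THF, 60 °C) into the alkenylstannane F7, and tin–lithium exchange with MeLi (THF, −78 °C) gives the alkenyllithium F8. F8 adds to F6; the alkoxide formed is 29, which lactonises to 30 on warming.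

**Further compounds**

F1 | step 10 | lithium cross-conjugated dienolate of 12 | [Li+].C=C([O-])/C=C/[C@H](O[Si](C)(C)C(C)(C)C)CCC(=C)C(=O)OC
F2 | step 10 | lithium enolate of 15 (C24=C25) | [Li+].C1C[C@@]2(C(=O)OC)CC[C@@H](O[Si](C)(C)C(C)(C)C)[C@@H]2C=C1[O-]
F3 | step 21 | cyclooct-4-enol (C10–OH, both epimers) | C/C1=C2\CC[C@@H](C)[C@@H]2CC(O)[C@H](C)[C@H]2C[C@@]3(C(=O)OC)CC[C@@H](O[Si](C)(C)C(C)(C)C)[C@@H]3C[C@]12O[Si](CC)(CC)CC
F4 | step 21 | S-methyl xanthate of F3 | C/C1=C2\CC[C@@H](C)[C@@H]2CC(OC(=S)SC)[C@H](C)[C@H]2C[C@@]3(C(=O)OC)CC[C@@H](O[Si](C)(C)C(C)(C)C)[C@@H]3C[C@]12O[Si](CC)(CC)CC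
F5 | step 19 | secondary alcohols from 22 and MeMgBr (both C2 epimers) | CCOC(=O)[C@H](C)[C@H]1C[C@@]2(C(=O)OC)CC[C@@H](O[Si](C)(C)C(C)(C)C)[C@@H]2C[C@]1(O[Si](CC)(CC)CC)C(C)O
F6 | step 19 | methyl ketone (C2 acetyl on C25) | CCOC(=O)[C@H](C)[C@H]1C[C@@]2(C(=O)OC)CC[C@@H](O[Si](C)(C)C(C)(C)C)[C@@H]2C[C@]1(O[Si](CC)(CC)CC)C(C)=O
F7 | step 19 | trimethyl[(3R)-3-methylcyclopent-1-en-1-yl]stannane | C[Sn](C)(C)C1=C[C@H](C)CC1
F8 | step 19 | [(3R)-3-methylcyclopent-1-en-1-yl]lithium | [Li]C1=C[C@H](C)CC1
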